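Primed locants number the side chain from the ring (C1' is the ring CH2).

A direct plan would buy the ring as a hydroquinone dimethyl ether and grow the chain towards it.
It would set C12' and the C10'=C11' geometry by an asymmetric iodo-aldol reaction of 4-methylpent-3-enal A1 with ethyl propiolate (iodoalkene A2), extend A2 by a B-alkyl Suzuki coupling with a hydroborated dienyne, methylaluminate the chain-end alkyne, couple it under nickel catalysis with the benzylic chloride A3, then desilylate and oxidise the arene diol A4 with (NH4)2Ce(NO3)6.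
Weak step 1, the iodo-aldol reaction that sets the only stereocentre: A1 is a β,γ-unsaturated aldehyde that conjugates and self-condenses, the iodosilane and adventitious HI can attack its trisubstituted alkene, and enantioselectivity for an unbranched enolisable aldehyde is uncertain.
Weak step 2, the hydroboration of a conjugated diene that also carries a silylalkyne, before the Suzuki coupling: regio- and chemoselectivity of the borane are not secured, and the dienyne itself would cost three steps.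
Weak step 3, the handling of the ring: four steps to A3, a silylation, a desilylation and a final oxidative demethylation of A4, seven operations that form no bond of the skeleton.

**Retrosynthetic overview**
Ring C1 is the carbonyl between C2 (chain) and C6 (methyl); ring C4 is the carbonyl between the two ring CH.
Key disconnection: the quinone ring itself. A Dötz benzannulation would close it in the last step from the terminal alkyne of the finished chain (C2, C3), the carbene carbon, Cα and Cβ of pentacarbonyl[(E)-1-methoxybut-2-enylidene]chromium (C4, C5, C6 with its methyl) and one CO ligand (C1); the cerium work-up would give the quinone and remove the only O-protecting group.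
Chain: C1'–C10' with 2'E and 6'E comes from farnesyl bromide (alkynylation at C1', excision of the terminal isopropylidene); C10'=C11' from a Michael-initiated Horner–Wadsworth–Emmons reaction; C12' (R) from Brown allylation of an enal; C14'=C15' from cross-metathesis.
The target has one carbocycle and it is closed last, so no hydroquinone ether is carried; 4-methylpent-3-enal, the diene hydroboration and the seven ring-handling operations do not occur.

Key step: step 11

Assumption: the facial preference of B-allyldiisopinocampheylborane established for simple 2-alkenals is taken to hold for the 2-substituted enal of step 7.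

**Route**

Step 1
Reactants: 1 (2E,6E)-1-bromo-3,7,11-trimethyldodeca-2,6,10-triene [(E,E)-farnesyl bromide]; 2 ethynyltri(propan-2-yl)silane
Product: 4 tri(propan-2-yl)[(4E,8E)-5,9,13-trimethyltetradeca-4,8,12-trien-1-yn-1-yl]silane, via alkynylmagnesium bromide 3 (not isolated)
Conditions: 2 (1.2 equiv), EtMgBr (1.15 equiv), THF, 50 °C; then CuBr·SMe2 (5 mol%), 1, THF, 0 to 50 °C
Reagents that add atoms: none
Why: Copper-catalysed SN2 allylic alkynylation of a primary allylic bromide by an alkynyl Grignard reagent should give the skipped enyne without touching the 2E and 6E alkenes bought with 1, the bulky silyl group keeping the alkyne inert until step 9.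

Step 2
Reactants: 4 tri(propan-2-yl)[(4E,8E)-5,9,13-trimethyltetradeca-4,8,12-trien-1-yn-1-yl]silane
Product: 6 {(4E,8E)-11-(3,3-dimethyloxiran-2-yl)-5,9-dimethylundeca-4,8-dien-1-yn-1-yl}tri(propan-2-yl)silane (racemic), via bromohydrin 5 (not isolated)
Conditions: N-bromosuccinimide (1.1 equiv), THF/H2O (3:1), 0 °C; then K2CO3, MeOH, rt
Reagents that add atoms: water, O
Why: In aqueous THF N-bromosuccinimide should attack the terminal, least hindered trisubstituted alkene of the coiled polyene (terminal-selective bromohydrin formation) and carbonate then closes the epoxide by intramolecular Williamson reaction; the racemic epoxide is acceptable because this carbon is excised in step 3.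

Step 3
Reactants: 6 {(4E,8E)-11-(3,3-dimethyloxiran-2-yl)-5,9-dimethylundeca-4,8-dien-1-yn-1-yl}tri(propan-2-yl)silane
Product: 7 (4E,8E)-4,8-dimethyl-12-[tri(propan-2-yl)silyl]dodeca-4,8-dien-11-ynal
Conditions: H5IO6 (1.2 equiv), THF/Et2O, 0 °C
Reagents that add atoms: none
Why: Periodic acid hydrates the trisubstituted epoxide and cleaves the glycol (Malaprade cleavage) to the C10' aldehyde and acetone under conditions that should leave the alkenes and the silylalkyne alone.

Step 4
Reactants: 7 (4E,8E)-4,8-dimethyl-12-[tri(propan-2-yl)silyl]dodeca-4,8-dien-11-ynal; 8 (4-methoxyphenyl)methanol; 9 ethyl 2-(diethoxyphosphoryl)prop-2-enoate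
Product: 12 ethyl (2E,6E,10E)-2-{[(4-methoxyphenyl)methoxy]methyl}-6,10-dimethyl-14-[tri(propan-2-yl)silyl]tetradeca-2,6,10-trien-13-ynoate, via sodium 4-methoxybenzyl oxide 10 (not isolated), via phosphonate carbanion 11 (not isolated)
Conditions: 8 (1.05 equiv), NaH (1.05 equiv), THF, 0 °C; 9 (1.1 equiv), −20 °C; then 7, −20 °C to rt
Reagents that add atoms: none
Why: The alkoxide adds to the vinylphosphonate (oxa-Michael addition) and the resulting α-substituted phosphonoacetate anion olefinates the aldehyde (Michael-initiated Horner–Wadsworth–Emmons reaction) under thermodynamic control, which should place the ester anti to the chain (2E) and so the future CH2OH syn to C9'.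

Step 5
Reactants: 12 ethyl (2E,6E,10E)-2-{[(4-methoxyphenyl)methoxy]methyl}-6,10-dimethyl-14-[tri(propan-2-yl)silyl]tetradeca-2,6,10-trien-13-ynoate
Product: 13 (2Z,6E,10E)-2-{[(4-methoxyphenyl)methoxy]methyl}-6,10-dimethyl-14-[tri(propan-2-yl)silyl]tetradeca-2,6,10-trien-13-yn-1-ol
Conditions: (i-Bu)2AlH (2.5 equiv), CH2Cl2, −78 °C; aq. potassium sodium tartrate
Reagents that add atoms: none
Why: (i-Bu)2AlH at low temperature should reduce the enoate in 1,2-fashion to the allylic alcohol that becomes C12', while the PMB ether keeps the second oxygenated carbon distinct (the descriptor changes to Z only through the CIP priorities).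

Step 6
Reactants: 13 (2Z,6E,10E)-2-{[(4-methoxyphenyl)methoxy]methyl}-6,10-dimethyl-14-[tri(propan-2-yl)silyl]tetradeca-2,6,10-trien-13-yn-1-ol
Product: 14 (2E,6E,10E)-2-{[(4-methoxyphenyl)methoxy]methyl}-6,10-dimethyl-14-[tri(propan-2-yl)silyl]tetradeca-2,6,10-trien-13-ynal
Conditions: MnO2 (15 equiv), CH2Cl2, rt
Reagents that add atoms: none
Why: MnO2 oxidises only the allylic alcohol, and the 2-substituted enal with the formyl group anti to the chain is the thermodynamic isomer, so material of the other geometry carried over from step 4 could be funnelled into it with a trace of iodine.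

Step 7
Reactants: 14 (2E,6E,10E)-2-{[(4-methoxyphenyl)methoxy]methyl}-6,10-dimethyl-14-[tri(propan-2-yl)silyl]tetradeca-2,6,10-trien-13-ynal
Product: 16 (4R,5E,9E,13E)-5-{[(4-methoxyphenyl)methoxy]methyl}-9,13-dimethyl-17-[tri(propan-2-yl)silyl]heptadeca-1,5,9,13-tetraen-16-yn-4-ol, via borinate 15 (not isolated)
Conditions: (+)-Ipc2BOMe (1.5 equiv), allylMgBr (1.4 equiv), Et2O, −78 °C to rt; then 14, −78 °C; then NaOH, H2O2, rt
Reagents that add atoms: allylmagnesium bromide, C=CC[Mg]Br
Why: Brown allylation through a closed chair transition state, in which B-allyldiisopinocampheylborane made from (+)-Ipc2BOMe (from (−)-α-pinene) should add to the Re face of the enal and so set C12' as R (4R in 16), the oxidative work-up releasing the alcohol.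

Step 8
Reactants: 16 (4R,5E,9E,13E)-5-{[(4-methoxyphenyl)methoxy]methyl}-9,13-dimethyl-17-[tri(propan-2-yl)silyl]heptadeca-1,5,9,13-tetraen-16-yn-4-ol; 17 2-methylbut-2-ene
Product: 18 (5R,6E,10E,14E)-6-{[(4-methoxyphenyl)methoxy]methyl}-2,10,14-trimethyl-18-[tri(propan-2-yl)silyl]octadeca-2,6,10,14-tetraen-17-yn-5-ol
Conditions: second-generation Grubbs catalyst (5 mol%), 17/CH2Cl2 (1:1), rt to 40 °C
Reagents that add atoms: none
Why: Olefin cross-metathesis of the monosubstituted alkene with excess 2-methylbut-2-ene should convert the allyl group into the prenyl group with loss of propene, the trisubstituted chain alkenes and the hindered silylalkyne being much slower partners for the ruthenium carbene.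

Step 9
Reactants: 18 (5R,6E,10E,14E)-6-{[(4-methoxyphenyl)methoxy]methyl}-2,10,14-trimethyl-18-[tri(propan-2-yl)silyl]octadeca-2,6,10,14-tetraen-17-yn-5-ol
Product: 19 (5R,6E,10E,14E)-6-{[(4-methoxyphenyl)methoxy]methyl}-2,10,14-trimethyloctadeca-2,6,10,14-tetraen-17-yn-5-ol
Conditions: Bu4NF (1.2 equiv), THF, 0 °C
Reagents that add atoms: none
Why: Fluoride cleaves the alkynyl C–Si bond at 0 °C and should leave the PMB ether, the free C12' alcohol and the skipped enyne intact.

Step 10
Reactants: 20 (1E)-1-bromoprop-1-ene; 21 hexacarbonylchromium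
Product: 24 pentacarbonyl[(2E)-1-methoxybut-2-en-1-ylidene]chromium, via (E)-prop-1-enyllithium 22 (not isolated), via lithium acylchromate 23 (not isolated)
Conditions: t-BuLi (2.0 equiv), Et2O, −78 °C; Cr(CO)6, Et2O, −78 °C to rt; then Me3OBF4, CH2Cl2/H2O, 0 °C
Reagents that add atoms: trimethyloxonium tetrafluoroborate, C[O+](C)C.F[B-](F)(F)F
Why: Fischer carbene synthesis, in which bromine–lithium exchange with retention gives (E)-propenyllithium, this adds to a CO ligand of Cr(CO)6, and the acylchromate is O-methylated by the oxonium salt.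

Step 11
Reactants: 19 (5R,6E,10E,14E)-6-{[(4-methoxyphenyl)methoxy]methyl}-2,10,14-trimethyloctadeca-2,6,10,14-tetraen-17-yn-5-ol; 24 pentacarbonyl[(2E)-1-methoxybut-2-en-1-ylidene]chromium
Product: 27 2-[(2E,6E,10E,12R)-12-hydroxy-11-(hydroxymethyl)-3,7,15-trimethylhexadeca-2,6,10,14-tetraen-1-yl]-6-methylcyclohexa-2,5-diene-1,4-dione, via arene tricarbonylchromium complex 25 (not isolated), via PMB ether quinone 26 (not isolated)
Conditions: 24 (1.5 equiv), THF (0.05 M), 50 °C, argon; then (NH4)2Ce(NO3)6 (8 equiv), MeCN/H2O (4:1), 0 °C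
Reagents that add atoms: water, O
Why: Loss of one CO from 24 lets the terminal alkyne insert into the Cr=C bond with its CH terminus bonded to the carbene carbon, CO insertion gives a dienylketene complex, and 6π-electrocyclisation onto Cβ of the propenyl group followed by tautomerisation gives the chromium-bound 4-methoxyphenol 25 (Dötz benzannulation). The closest known reaction type is the benzannulation of alkenyl(methoxy)carbene chromium complexes with terminal alkynes, including 1,4-enynes that carry isoprenoid chains, followed by cerium oxidation to 2,6-disubstituted benzoquinones. The single ring closes by this formal [3+2+1] assembly, a 6π electrocyclic closure that forms the ring bonds C3–C4, C1–C2 and C1–C6 in one operation. No stereocentre is created, and C12' should be untouched at 50 °C under neutral conditions. The step needs regioselectivity (chain next to the CO-derived carbon, so that chain and methyl flank C1), which the terminal alkyne secures because its larger substituent ends beside the phenol carbon while the methyl sits on Cβ, and chemoselectivity for the alkyne over the four trisubstituted alkenes, which do not react with the carbene at this temperature. The cerium work-up then oxidises the chromium, converts the 4-methoxyphenol into the quinone (water adds at C4, methanol leaves) and cleaves the PMB ether by single-electron oxidation, both standard uses of this reagent.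

**Compound list**

1 | (2E,6E)-1-bromo-3,7,11-trimethyldodeca-2,6,10-triene | CC(C)=CCC/C(C)=C/CC/C(C)=C/CBr | starting material
2 | ethynyltri(propan-2-yl)silane | C#C[Si](C(C)C)(C(C)C)C(C)C | starting material
3 | bromo{[tri(propan-2-yl)silyl]ethynyl}magnesium | CC(C)[Si](C#C[Mg]Br)(C(C)C)C(C)C | intermediate
4 | tri(propan-2-yl)[(4E,8E)-5,9,13-trimethyltetradeca-4,8,12-trien-1-yn-1-yl]silane | CC(C)=CCC/C(C)=C/CC/C(C)=C/CC#C[Si](C(C)C)(C(C)C)C(C)C | intermediate
5 | (4E,8E)-12-bromo-5,9,13-trimethyl-1-[tri(propan-2-yl)silyl]tetradeca-4,8-dien-1-yn-13-ol (racemic) | CC(C)(O)C(Br)CC/C(C)=C/CC/C(C)=C/CC#C[Si](C(C)C)(C(C)C)C(C)C | intermediate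
6 | {(4E,8E)-11-(3,3-dimethyloxiran-2-yl)-5,9-dimethylundeca-4,8-dien-1-yn-1-yl}tri(propan-2-yl)silane (racemic) | CC1(C)OC1CC/C(C)=C/CC/C(C)=C/CC#C[Si](C(C)C)(C(C)C)C(C)C | intermediate
7 | (4E,8E)-4,8-dimethyl-12-[tri(propan-2-yl)silyl]dodeca-4,8-dien-11-ynal | O=CCC/C(C)=C/CC/C(C)=C/CC#C[Si](C(C)C)(C(C)C)C(C)C | intermediate
8 | (4-methoxyphenyl)methanol | COc1ccc(CO)cc1 | starting material
9 | ethyl 2-(diethoxyphosphoryl)prop-2-enoate | C=C(C(=O)OCC)P(=O)(OCC)OCC | starting material
10 | sodium (4-methoxyphenyl)methanolate | COc1ccc(C[O-])cc1.[Na+] | intermediate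
11 | sodium 1-(diethoxyphosphoryl)-1-(ethoxycarbonyl)-2-[(4-methoxyphenyl)methoxy]ethan-1-ide | CCOC(=O)[C-](COCc1ccc(OC)cc1)P(=O)(OCC)OCC.[Na+] | intermediate
12 | ethyl (2E,6E,10E)-2-{[(4-methoxyphenyl)methoxy]methyl}-6,10-dimethyl-14-[tri(propan-2-yl)silyl]tetradeca-2,6,10-trien-13-ynoate | CCOC(=O)/C(COCc1ccc(OC)cc1)=C/CC/C(C)=C/CC/C(C)=C/CC#C[Si](C(C)C)(C(C)C)C(C)C | intermediate
13 | (2Z,6E,10E)-2-{[(4-methoxyphenyl)methoxy]methyl}-6,10-dimethyl-14-[tri(propan-2-yl)silyl]tetradeca-2,6,10-trien-13-yn-1-ol | OC/C(COCc1ccc(OC)cc1)=C/CC/C(C)=C/CC/C(C)=C/CC#C[Si](C(C)C)(C(C)C)C(C)C | intermediate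
14 | (2E,6E,10E)-2-{[(4-methoxyphenyl)methoxy]methyl}-6,10-dimethyl-14-[tri(propan-2-yl)silyl]tetradeca-2,6,10-trien-13-ynal | O=C/C(COCc1ccc(OC)cc1)=C/CC/C(C)=C/CC/C(C)=C/CC#C[Si](C(C)C)(C(C)C)C(C)C | intermediate
15 | diisopinocampheylborinic ester of 16 (O–B bond at C4 of 16; isopinocampheyl groups 1S,2R,3S,5S) | C=CC[C@@H](OB([C@H]1C[C@H]2C[C@@H]([C@@H]1C)C2(C)C)[C@H]1C[C@H]2C[C@@H]([C@@H]1C)C2(C)C)/C(=C/CC/C(C)=C/CC/C(C)=C/CC#C[Si](C(C)C)(C(C)C)C(C)C)COCc1ccc(OC)cc1 | intermediate
16 | (4R,5E,9E,13E)-5-{[(4-methoxyphenyl)methoxy]methyl}-9,13-dimethyl-17-[tri(propan-2-yl)silyl]heptadeca-1,5,9,13-tetraen-16-yn-4-ol | C=CC[C@@H](O)/C(=C/CC/C(C)=C/CC/C(C)=C/CC#C[Si](C(C)C)(C(C)C)C(C)C)COCc1ccc(OC)cc1 | intermediate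
17 | 2-methylbut-2-ene | CC=C(C)C | starting material
18 | (5R,6E,10E,14E)-6-{[(4-methoxyphenyl)methoxy]methyl}-2,10,14-trimethyl-18-[tri(propan-2-yl)silyl]octadeca-2,6,10,14-tetraen-17-yn-5-ol | CC(C)=CC[C@@H](O)/C(=C/CC/C(C)=C/CC/C(C)=C/CC#C[Si](C(C)C)(C(C)C)C(C)C)COCc1ccc(OC)cc1 | intermediate
19 | (5R,6E,10E,14E)-6-{[(4-methoxyphenyl)methoxy]methyl}-2,10,14-trimethyloctadeca-2,6,10,14-tetraen-17-yn-5-ol | CC(C)=CC[C@@H](O)/C(=C/CC/C(C)=C/CC/C(C)=C/CC#C)COCc1ccc(OC)cc1 | intermediate
20 | (1E)-1-bromoprop-1-ene | C/C=C/Br | starting material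
21 | hexacarbonylchromium | O=C=[Cr](=C=O)(=C=O)(=C=O)(=C=O)=C=O | starting material
22 | (1E)-prop-1-en-1-yllithium | C/C=C/[Li] | intermediate
23 | lithium pentacarbonyl[(2E)-1-oxidobut-2-en-1-ylidene]chromate | C/C=C/C([O-])=[Cr](=C=O)(=C=O)(=C=O)(=C=O)=C=O.[Li+] | intermediate
24 | pentacarbonyl[(2E)-1-methoxybut-2-en-1-ylidene]chromium | C/C=C/C(OC)=[Cr](=C=O)(=C=O)(=C=O)(=C=O)=C=O | intermediate
25 | tricarbonyl{η6-2-[(2E,6E,10E,12R)-12-hydroxy-11-{[(4-methoxyphenyl)methoxy]methyl}-3,7,15-trimethylhexadeca-2,6,10,14-tetraen-1-yl]-4-methoxy-6-methylphenol}chromium (the Cr(CO)3 unit is written as a separate fragment) | CC(C)=CC[C@@H](O)/C(=C/CC/C(C)=C/CC/C(C)=C/Cc1cc(OC)cc(C)c1O)COCc1ccc(OC)cc1.O=C=[Cr](=C=O)=C=O | intermediate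
26 | 2-[(2E,6E,10E,12R)-12-hydroxy-11-{[(4-methoxyphenyl)methoxy]methyl}-3,7,15-trimethylhexadeca-2,6,10,14-tetraen-1-yl]-6-methylcyclohexa-2,5-diene-1,4-dione | CC(C)=CC[C@@H](O)/C(=C/CC/C(C)=C/CC/C(C)=C/CC1=CC(=O)C=C(C)C1=O)COCc1ccc(OC)cc1 | intermediate
27 | 2-[(2E,6E,10E,12R)-12-hydroxy-11-(hydroxymethyl)-3,7,15-trimethylhexadeca-2,6,10,14-tetraen-1-yl]-6-methylcyclohexa-2,5-diene-1,4-dione | CC(C)=CC[C@@H](O)/C(=C/CC/C(C)=C/CC/C(C)=C/CC1=CC(=O)C=C(C)C1=O)CO | target

**Step count and risks**

Total: 11 steps. Longest linear sequence: 10 steps (steps 1 to 9 and 11).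

Steps most likely to fail:

1. Step 11. The dienylketene intermediate may be diverted to cyclobutenone, furan or two-alkyne products, and the long cerium work-up that PMB cleavage demands may oxidise the polyene or let the C12' hydroxyl trap the benzylic cation as a 4-methoxybenzylidene acetal. Fallback: the ring is bought, not built; the fallback sets out from 1 and comes back at 27. 1-Bromo-2,5-dimethoxy-3-methylbenzene F1 would be converted (Mg, THF) into bromo(2,5-dimethoxy-3-methylphenyl)magnesium F2 and coupled with 1 (CuBr·SMe2 cat.) to the farnesylarene F3. The operations of steps 2 to 8 would then be run on F3, through the bromohydrin F4, the epoxide F5, the aldehyde F6, the enoate F7 (with 8, 9 and carbanion 11), the allylic alcohol F8, the enal F9, the borinate F10, the homoallylic alcohol F11 and, with 17, the prenyl carbinol F12. (NH4)2Ce(NO3)6 in MeCN/H2O would finally demethylate the arene oxidatively to 26 and cleave its PMB ether to 27.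

2. Step 8. Secondary metathesis at the trisubstituted chain alkenes, stalling at the ethylidene stage, or catalyst loss on the silylalkyne may occur. Fallback: the prenyl group is added directly and the stereocentre is set by ketone reduction; the fallback sets out from 14 and comes back at 18. (3-Methylbut-2-en-1-yl)barium chloride (from 1-chloro-3-methylbut-2-ene and barium activated from BaI2 and lithium biphenylide, THF, −78 °C) would add through its α-carbon to 14 to give the racemic prenyl carbinol F13. Dess–Martin periodinane (NaHCO3, CH2Cl2) would oxidise it to the dienone F14. Corey–Bakshi–Shibata reduction with (S)-2-methyl-CBS-oxazaborolidine and catecholborane at −78 °C, the alkenyl group acting as the large substituent, should give 18 with 5R configuration.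

3. Step 4. The oxa-Michael addition may reverse (loss of 4-methoxybenzyl oxide from 11, or from 12 by an SN2' path) and E/Z control may erode. Fallback: the enal is made by a Wittig directed aldol condensation; the fallback sets out from 7 and comes back at 14, passing over steps 5 and 6. 3-[(4-Methoxyphenyl)methoxy]propanal F15 would be condensed with cyclohexylamine to the imine F16. Its lithium aza-enolate (lithium diisopropylamide, THF, −78 °C) would add to 7 to give the β-hydroxy imine F17. Aqueous oxalic acid would hydrolyse and dehydrate F17 to the thermodynamic (E)-enal 14.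

**Further compounds**

F1 | step 11 | 1-bromo-2,5-dimethoxy-3-methylbenzene | COc1cc(C)c(OC)c(Br)c1
F2 | step 11 | bromo(2,5-dimethoxy-3-methylphenyl)magnesium | COc1cc(C)c(OC)c([Mg]Br)c1
F3 | step 11 | 1-[(2E,6E)-3,7,11-trimethyldodeca-2,6,10-trien-1-yl]-2,5-dimethoxy-3-methylbenzene | CC(C)=CCC/C(C)=C/CC/C(C)=C/Cc1cc(OC)cc(C)c1OC
F4 | step 11 | (6E,10E)-3-bromo-12-(2,5-dimethoxy-3-methylphenyl)-2,6,10-trimethyldodeca-6,10-dien-2-ol (racemic) | CC(C)(O)C(Br)CC/C(C)=C/CC/C(C)=C/Cc1cc(OC)cc(C)c1OC
F5 | step 11 | 2-[(3E,7E)-9-(2,5-dimethoxy-3-methylphenyl)-3,7-dimethylnona-3,7-dien-1-yl]-3,3-dimethyloxirane (racemic) | CC1(C)OC1CC/C(C)=C/CC/C(C)=C/Cc1cc(OC)cc(C)c1OC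
F6 | step 11 | (4E,8E)-10-(2,5-dimethoxy-3-methylphenyl)-4,8-dimethyldeca-4,8-dienal | O=CCC/C(C)=C/CC/C(C)=C/Cc1cc(OC)cc(C)c1OC
F7 | step 11 | ethyl (2E,6E,10E)-12-(2,5-dimethoxy-3-methylphenyl)-2-{[(4-methoxyphenyl)methoxy]methyl}-6,10-dimethyldodeca-2,6,10-trienoate | CCOC(=O)/C(COCc1ccc(OC)cc1)=C/CC/C(C)=C/CC/C(C)=C/Cc1cc(OC)cc(C)c1OC
F8 | step 11 | (2Z,6E,10E)-12-(2,5-dimethoxy-3-methylphenyl)-2-{[(4-methoxyphenyl)methoxy]methyl}-6,10-dimethyldodeca-2,6,10-trien-1-ol | OC/C(COCc1ccc(OC)cc1)=C/CC/C(C)=C/CC/C(C)=C/Cc1cc(OC)cc(C)c1OC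
F9 | step 11 | (2E,6E,10E)-12-(2,5-dimethoxy-3-methylphenyl)-2-{[(4-methoxyphenyl)methoxy]methyl}-6,10-dimethyldodeca-2,6,10-trienal | O=C/C(COCc1ccc(OC)cc1)=C/CC/C(C)=C/CC/C(C)=C/Cc1cc(OC)cc(C)c1OC
F10 | step 11 | diisopinocampheylborinic ester of F11 | C=CC[C@@H](OB([C@H]1C[C@H]2C[C@@H]([C@@H]1C)C2(C)C)[C@H]1C[C@H]2C[C@@H]([C@@H]1C)C2(C)C)/C(=C/CC/C(C)=C/CC/C(C)=C/Cc1cc(OC)cc(C)c1OC)COCc1ccc(OC)cc1
F11 | step 11 | (4R,5E,9E,13E)-15-(2,5-dimethoxy-3-methylphenyl)-5-{[(4-methoxyphenyl)methoxy]methyl}-9,13-dimethylpentadeca-1,5,9,13-tetraen-4-ol | C=CC[C@@H](O)/C(=C/CC/C(C)=C/CC/C(C)=C/Cc1cc(OC)cc(C)c1OC)COCc1ccc(OC)cc1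
F12 | step 11 | (5R,6E,10E,14E)-16-(2,5-dimethoxy-3-methylphenyl)-6-{[(4-methoxyphenyl)methoxy]methyl}-2,10,14-trimethylhexadeca-2,6,10,14-tetraen-5-ol | CC(C)=CC[C@@H](O)/C(=C/CC/C(C)=C/CC/C(C)=C/Cc1cc(OC)cc(C)c1OC)COCc1ccc(OC)cc1
F13 | step 8 | (6E,10E,14E)-6-{[(4-methoxyphenyl)methoxy]methyl}-2,10,14-trimethyl-18-[tri(propan-2-yl)silyl]octadeca-2,6,10,14-tetraen-17-yn-5-ol (racemic) | CC(C)=CCC(O)/C(=C/CC/C(C)=C/CC/C(C)=C/CC#C[Si](C(C)C)(C(C)C)C(C)C)COCc1ccc(OC)cc1
F14 | step 8 | (6E,10E,14E)-6-{[(4-methoxyphenyl)methoxy]methyl}-2,10,14-trimethyl-18-[tri(propan-2-yl)silyl]octadeca-2,6,10,14-tetraen-17-yn-5-one | CC(C)=CCC(=O)/C(=C/CC/C(C)=C/CC/C(C)=C/CC#C[Si](C(C)C)(C(C)C)C(C)C)COCc1ccc(OC)cc1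
F15 | step 4 | 3-[(4-methoxyphenyl)methoxy]propanal | COc1ccc(COCCC=O)cc1
F16 | step 4 | N-cyclohexyl-3-[(4-methoxyphenyl)methoxy]propan-1-imine | COc1ccc(COCCC=NC2CCCCC2)cc1
F17 | step 4 | (6E,10E)-2-[(cyclohexylimino)methyl]-1-[(4-methoxyphenyl)methoxy]-6,10-dimethyl-14-[tri(propan-2-yl)silyl]tetradeca-6,10-dien-13-yn-3-ol | COc1ccc(COCC(C=NC2CCCCC2)C(O)CC/C(C)=C/CC/C(C)=C/CC#C[Si](C(C)C)(C(C)C)C(C)C)cc1
A1 | direct plan | 4-methylpent-3-enal | CC(C)=CCC=O
A2 | direct plan | ethyl (2Z)-2-[(1R)-1-hydroxy-4-methylpent-3-en-1-yl]-3-iodoprop-2-enoate | CCOC(=O)/C(=C\I)[C@H](O)CC=C(C)C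
A3 | direct plan | 1-(chloromethyl)-2,5-dimethoxy-3-methylbenzene | COc1cc(C)c(OC)c(CCl)c1
A4 | direct plan | (2E,6E,10E,12R)-1-(2,5-dimethoxy-3-methylphenyl)-11-(hydroxymethyl)-3,7,15-trimethylhexadeca-2,6,10,14-tetraen-12-ol | CC(C)=CC[C@@H](O)/C(=C/CC/C(C)=C/CC/C(C)=C/Cc1cc(OC)cc(C)c1OC)CO
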